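The cis-octalin is cut by an anionic oxy-Cope rearrangement. In naphthalene numbering the ring A alkene C5=C6, the fusion carbon C4a, the ring B methylene C4 and the ring B alkene C3=C2 form a 1,5-diene with C4a–C4 as its central bond. With oxygen on C2 this maps back onto a 2-isopropenyl-1,3,3-trimethylbicyclo[2.2.2]oct-5-en-2-ol. In one operation the [3,3] shift closes ring B, opens the cage to ring A, fixes the cis fusion and gives the C2 enolate, trapped as the triflate. That triflate is joined to a separately made ethynyl-1,2-dioxane; alkyne saturation and oxidation to the acid complete the target.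

Key step: step 5

Remark on the chemistry: the primary alcohol is carried as its tert-butyldiphenylsilyl ether (chosen to survive acidic perhydrolysis), and commercial 1-methylcyclohexa-1,3-diene is assumed usable after distillation, any 2-methyl isomer giving an adduct that is removed together with the exo isomer of 3.

Step 1
Reactants: 1 1-methylcyclohexa-1,3-diene; 2 acrolein
Product: 3 (1R,2R,4R)-1-methylbicyclo[2.2.2]oct-5-ene-2-carbaldehyde (formyl endo and next to the methyl bridgehead)
Conditions: (5S)-5-benzyl-2,2,3-trimethylimidazolidin-4-one·HCl (10 mol %), MeCN/H2O, rt; chromatographic removal of the exo adduct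
Reagents that add atoms: none
Why: Iminium-catalysed enantioselective Diels–Alder reaction, in which the benzyl group of the catalyst should block one face of the acrolein iminium ion so that the diene adds endo to the Si face of the α-carbon with its unsubstituted terminus on the β-carbon (ortho orientation), setting C1, C2 and C4 in one event; the exo adduct, which would lead to the antipodal ketone, is removed here, and the (5R) catalyst would be taken if the facial sense turned out opposite.

Step 2
Reactants: 3 (1R,2R,4R)-1-methylbicyclo[2.2.2]oct-5-ene-2-carbaldehyde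
Product: 4 (1R,4R)-1-methylbicyclo[2.2.2]oct-5-en-2-one
Conditions: Cu(OAc)2 (cat.), 2,2'-bipyridine (cat.), DABCO, O2 (1 atm), DMF, 40 °C
Reagents that add atoms: dioxygen, O=O
Why: Copper-catalysed aerobic oxidative deformylation of an α-branched aldehyde, in which the enol is oxygenated at C2 and the α-peroxy aldehyde collapses to ketone and formate, so the C2 stereocentre disappears while both bridgeheads are untouched.

Step 3
Reactants: 4 (1R,4R)-1-methylbicyclo[2.2.2]oct-5-en-2-one
Product: 6 (1R,4S)-1,3,3-trimethylbicyclo[2.2.2]oct-5-en-2-one, via monomethyl ketone 5 (not isolated)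
Conditions: KOt-Bu (3 equiv), MeI (5 equiv), THF, 0 °C to rt
Reagents that add atoms: iodomethane, CI
Why: Exhaustive enolate C-methylation, which can only occur at C3 because C1 is a quaternary bridgehead, so two successive alkylations give the gem-dimethyl ketone and create no stereocentre.

Step 4
Reactants: 6 (1R,4S)-1,3,3-trimethylbicyclo[2.2.2]oct-5-en-2-one; 7 2-bromopropene
Product: 9 (1R,2S,4S)-1,3,3-trimethyl-2-(prop-1-en-2-yl)bicyclo[2.2.2]oct-5-en-2-ol (isopropenyl syn to the C5=C6 bridge), via isopropenyllithium 8 (not isolated)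
Conditions: 7, t-BuLi (2 equiv), Et2O, −78 °C; then 6, THF, −78 to 0 °C; H2O
Reagents that add atoms: none
Why: Bromine–lithium exchange then 1,2-addition of the alkenyllithium to a ketone that cannot enolise; the reagent should come in over the flat C5=C6 bridge and not past the inward C–H bonds of the C7–C8 bridge, which sets C2 with the isopropenyl group syn to the alkene, and the minor epimer is removed by chromatography.

Step 5
Reactants: 9 (1R,2S,4S)-1,3,3-trimethyl-2-(prop-1-en-2-yl)bicyclo[2.2.2]oct-5-en-2-ol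
Product: 12 (4aR,8aS)-1,1,3,6-tetramethyl-1,4,4a,7,8,8a-hexahydronaphthalen-2-yl trifluoromethanesulfonate, via potassium alkoxide 10 (not isolated), via potassium enolate 11 (not isolated)
Conditions: KHMDS (1.2 equiv), 18-crown-6, THF, 0 °C to rt; then PhNTf2, −78 to 0 °C
Reagents that add atoms: N-phenylbis(trifluoromethanesulfonimide), O=S(=O)(N(c1ccccc1)S(=O)(=O)C(F)(F)F)C(F)(F)F
Why: KHMDS with 18-crown-6 turns 9 into the dissociated alkoxide 10, whose charge weakens the adjacent C1–C2 bond of the bicycle and triggers a concerted suprafacial [3,3] shift through the boat-like array imposed by the cage: the isopropenyl CH2 bonds to C5 of the etheno bridge while C1–C2 breaks, giving enolate 11, which PhNTf2 sulfonylates on oxygen. The closest known reaction type is the anionic oxy-Cope rearrangement of 2-alkenylbicyclo[2.2.2]oct-5-en-2-ols to cis-fused octalone enolates, combined with regiospecific enolate O-triflation. Ring B (C4a–C4–C3–C2–C1–C8a of the product) is closed by the sigmatropic C4–C4a bond formation, whereas ring A is not closed but released from the bridged system when the old bridgehead bond breaks, with its C5=C6 alkene already in place. The one new stereocentre, C4a, is dictated by the tether, since the isopropenyl terminus can reach the etheno bridge only on the face turned toward the carbinol bridge, which puts H4a cis to H8a; C8a is the former Diels–Alder bridgehead. The step needs the alkenyl group syn to the etheno bridge, secured in step 4, and a single enolate regioisomer, secured because the enolate is born at C2=C3 and C1 is quaternary, so the leaving group lands exactly on C2. The driving force is release of the bicyclo[2.2.2] strain together with formation of the delocalised enolate.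

Step 6
Reactants: 13 geranyl acetate
Product: 14 6,7-epoxygeranyl acetate (racemic at C6)
Conditions: mCPBA (1.0 equiv), CH2Cl2, −10 to 0 °C
Reagents that add atoms: 3-chloroperoxybenzoic acid, OOC(=O)c1cccc(Cl)c1
Why: Prilezhaev epoxidation that selects the remote, electron-richer trisubstituted alkene because the 2,3-alkene is deactivated by the allylic acetate; the new stereocentre is formed racemic and is cut out in the next step.

Step 7
Reactants: 14 6,7-epoxygeranyl acetate
Product: 16 (E)-6-acetoxy-4-methylhex-4-enal, via glycol 15 (not isolated)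
Conditions: H5IO6 (1.1 equiv), THF/H2O, 0 °C
Reagents that add atoms: none
Why: Acidic hydration of the epoxide to glycol 15 (water entering at the tertiary carbon) and periodate glycol cleavage in one pot, which releases acetone and leaves the E-alkene and the acetate untouched.

Step 8
Reactants: 16 (E)-6-acetoxy-4-methylhex-4-enal; 17 (R)-4-benzyl-3-propionyloxazolidin-2-one
Product: 19 (R)-4-benzyl-3-[(2R,3S,6E)-8-acetoxy-3-hydroxy-2,6-dimethyloct-6-enoyl]oxazolidin-2-one (syn aldol adduct), via Z-boron enolate 18 (not isolated)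
Conditions: 17, n-Bu2BOTf, i-Pr2NEt, CH2Cl2, 0 °C; then 16, −78 to 0 °C; pH 7 buffer, MeOH, H2O2, 0 °C
Reagents that add atoms: none
Why: Evans boron aldol reaction, in which the Z-enolate 18 reacts through a Zimmerman–Traxler chair with the imide dipoles opposed, so the benzyl group of the (R)-auxiliary screens one enolate face and the (2R,3S)-syn pair is set under auxiliary control.

Step 9
Reactants: 19 syn aldol adduct
Product: 20 (2E,6S,7S)-6,8-dihydroxy-3,7-dimethyloct-2-en-1-yl acetate
Conditions: NaBH4, THF/H2O, 0 °C to rt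
Reagents that add atoms: none
Why: Borohydride reduction of the activated exocyclic imide carbonyl, which is far more electrophilic than the alkyl acetate, should release the auxiliary and give the primary alcohol without touching the ester or the α-stereocentre.

Step 10
Reactants: 20 (2E,6S,7S)-6,8-dihydroxy-3,7-dimethyloct-2-en-1-yl acetate
Product: 21 (2E,6S,7S)-8-[(tert-butyldiphenylsilyl)oxy]-6-hydroxy-3,7-dimethyloct-2-en-1-yl acetate
Conditions: TBDPSCl (1.05 equiv), imidazole, CH2Cl2, 0 °C
Reagents that add atoms: tert-butyl(chloro)diphenylsilane, CC(C)(C)[Si](Cl)(c1ccccc1)c1ccccc1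
Why: Silyl ether formation under steric control, the bulky chlorosilane reacting at the primary hydroxyl only; this silyl group is chosen because it must survive the acidic perhydrolysis in step 14.

Step 11
Reactants: 21 primary silyl ether
Product: 22 (2E,6S,7S)-8-[(tert-butyldiphenylsilyl)oxy]-3,7-dimethyl-6-(methylsulfonyloxy)oct-2-en-1-yl acetate
Conditions: MsCl, Et3N, CH2Cl2, 0 °C
Reagents that add atoms: methanesulfonyl chloride, CS(=O)(=O)Cl
Why: Sulfonylation of the remaining secondary alcohol at oxygen, hence with retention at carbon, which installs the leaving group for the later inversion.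

Step 12
Reactants: 22 mesylate acetate
Product: 23 (2S,3S,6E)-1-[(tert-butyldiphenylsilyl)oxy]-8-hydroxy-2,6-dimethyloct-6-en-3-yl methanesulfonate
Conditions: K2CO3 (cat.), MeOH, 0 °C
Reagents that add atoms: none
Why: Carbonate-catalysed transesterification with methanol removes the acetate alone, since the unactivated secondary mesylate and the silyl ether should be inert to brief mild methanolysis.

Step 13
Reactants: 23 allylic alcohol mesylate
Product: 24 (2S,3S)-1-[(tert-butyldiphenylsilyl)oxy]-5-[(2R,3R)-3-(hydroxymethyl)-2-methyloxiran-2-yl]-2-methylpentan-3-yl methanesulfonate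
Conditions: Ti(Oi-Pr)4 (10 mol %), D-(−)-diethyl tartrate (12 mol %), t-BuOOH, 4 Å MS, CH2Cl2, −20 °C
Reagents that add atoms: tert-butyl hydroperoxide, CC(C)(C)OO
Why: Sharpless asymmetric epoxidation, in which the titanium D-(−)-tartrate complex delivers oxygen to the face of the (E)-allylic alcohol that gives the (2R,3R)-epoxy alcohol under reagent control.

Step 14
Reactants: 24 (2R,3R)-epoxy alcohol mesylate
Product: 25 (2S,3S,6S,7R)-1-[(tert-butyldiphenylsilyl)oxy]-6-hydroperoxy-7,8-dihydroxy-2,6-dimethyloctan-3-yl methanesulfonate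
Conditions: anhydrous H2O2 in Et2O (excess), phosphomolybdic acid (cat.), rt
Reagents that add atoms: hydrogen peroxide, OO
Why: Acid-catalysed perhydrolysis of an epoxide, in which hydrogen peroxide opens the activated oxirane at the tertiary carbon, which carries most of the positive charge, from the side opposite the leaving oxygen, so the future quaternary dioxane carbon is formed with inversion while the mesylate is inert to acid.

Step 15
Reactants: 25 hydroperoxy diol mesylate
Product: 26 (1R)-1-[(3S,6R)-6-{(2S)-1-[(tert-butyldiphenylsilyl)oxy]propan-2-yl}-3-methyl-1,2-dioxan-3-yl]ethane-1,2-diol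
Conditions: KOt-Bu (1.05 equiv), 18-crown-6 (cat.), THF, −20 to 0 °C
Reagents that add atoms: none
Why: Intramolecular SN2 alkylation of the hydroperoxide anion (the most acidic and, through the α-effect, most nucleophilic oxygen) at the mesylate carbon in a 6-exo-tet closure, which forms the 1,2-dioxane and inverts the former aldol carbinol centre.

Step 16
Reactants: 26 dioxane diol
Product: 27 (3S,6R)-6-{(2S)-1-[(tert-butyldiphenylsilyl)oxy]propan-2-yl}-3-methyl-1,2-dioxane-3-carbaldehyde
Conditions: NaIO4, THF/pH 7 buffer, 0 °C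
Reagents that add atoms: none
Why: Periodate glycol cleavage (Malaprade reaction) of the terminal 1,2-diol gives an aldehyde on a quaternary carbon that cannot enolise, and periodate does not touch the dialkyl peroxide.

Step 17
Reactants: 27 dioxane aldehyde
Product: 28 tert-butyl{(2S)-2-[(3R,6S)-6-ethynyl-6-methyl-1,2-dioxan-3-yl]propoxy}diphenylsilane
Conditions: dimethyl (1-diazo-2-oxopropyl)phosphonate, K2CO3, MeOH, 0 °C to rt
Reagents that add atoms: dimethyl (1-diazo-2-oxopropyl)phosphonate, COP(=O)(OC)C(=[N+]=[N-])C(C)=O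
Why: Ohira–Bestmann homologation, in which the diazomethylphosphonate anion formed by methanolysis adds to the aldehyde and the alkylidene carbene rearranges by 1,2-hydrogen shift to the terminal alkyne; the quaternary centre is not involved.

Step 18
Reactants: 12 enol triflate; 28 ethynyl dioxane
Product: 29 tert-butyl{(2S)-2-[(3R,6S)-6-methyl-6-{[(4aR,8aS)-1,1,3,6-tetramethyl-1,4,4a,7,8,8a-hexahydronaphthalen-2-yl]ethynyl}-1,2-dioxan-3-yl]propoxy}diphenylsilane
Conditions: PdCl2(PPh3)2 (5 mol %), CuI (10 mol %), i-Pr2NH, DMF, rt to 40 °C, degassed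
Reagents that add atoms: none
Why: Sonogashira coupling of an enol triflate with a terminal alkyne, a reaction type that accepts 2,6,6-trisubstituted cyclohexenyl triflates and is compatible with dialkyl peroxides, joins C2 to the side chain without touching any stereocentre.

Step 19
Reactants: 29 enyne
Product: 31 tert-butyl{(2S)-2-[(3R,6R)-6-methyl-6-{2-[(4aR,8aS)-1,1,3,6-tetramethyl-1,4,4a,7,8,8a-hexahydronaphthalen-2-yl]ethyl}-1,2-dioxan-3-yl]propoxy}diphenylsilane, via Z-diene 30 (not isolated)
Conditions: KO2CN=NCO2K (excess, in portions), AcOH, MeOH/CH2Cl2, 0 °C to rt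
Reagents that add atoms: none
Why: Diimide transfers hydrogen in a concerted syn fashion to the alkyne and then to the strained Z-alkene 30 much faster than to the trisubstituted and tetrasubstituted ring alkenes, and it does not reduce the O–O bond.

Step 20
Reactants: 31 saturated silyl ether
Product: 32 (2S)-2-[(3R,6R)-6-methyl-6-{2-[(4aR,8aS)-1,1,3,6-tetramethyl-1,4,4a,7,8,8a-hexahydronaphthalen-2-yl]ethyl}-1,2-dioxan-3-yl]propan-1-ol
Conditions: TBAF, AcOH (1:1), THF, rt
Reagents that add atoms: none
Why: Fluoride-induced desilylation, buffered with acetic acid so that the peroxide, whose ring C–H is base-sensitive, is not exposed to unbuffered fluoride.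

Step 21
Reactants: 32 primary alcohol
Product: 33 (2R)-2-[(3R,6R)-6-methyl-6-{2-[(4aR,8aS)-1,1,3,6-tetramethyl-1,4,4a,7,8,8a-hexahydronaphthalen-2-yl]ethyl}-1,2-dioxan-3-yl]propanal
Conditions: Dess–Martin periodinane, pyridine, CH2Cl2, 0 °C; crude aldehyde used at once
Reagents that add atoms: none
Why: Dess–Martin oxidation under buffered conditions stops at the aldehyde and should avoid both epimerisation of the α-carbon and β-elimination of the peroxide oxygen.

Step 22
Reactants: 33 aldehyde
Product: 34 (2R)-2-[(3R,6R)-6-methyl-6-{2-[(4aR,8aS)-1,1,3,6-tetramethyl-1,4,4a,7,8,8a-hexahydronaphthalen-2-yl]ethyl}-1,2-dioxan-3-yl]propanoic acid (CNP0122760.1)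
Conditions: NaClO2, NaH2PO4, 2-methylbut-2-ene (large excess), t-BuOH/H2O, 0 °C to rt
Reagents that add atoms: sodium chlorite, [Na+].[O-]Cl=O
Why: Pinnick oxidation, in which chlorous acid converts the aldehyde into the acid at mildly acidic pH without epimerisation, while the large excess of 2-methylbut-2-ene takes up the hypochlorous acid before it can attack the ring alkenes.

Compound list
1 | 1-methylcyclohexa-1,3-diene | CC1=CC=CCC1 | starting material
2 | acrolein | C=CC=O | starting material
3 | (1R,2R,4R)-1-methylbicyclo[2.2.2]oct-5-ene-2-carbaldehyde (endo) | C[C@@]12CC[C@@H](C=C1)C[C@H]2C=O | intermediate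
4 | (1R,4R)-1-methylbicyclo[2.2.2]oct-5-en-2-one | C[C@@]12CC[C@@H](C=C1)CC2=O | intermediate
5 | 1,3-dimethylbicyclo[2.2.2]oct-5-en-2-one (bridgeheads as in 4, both C3 epimers) | C[C@@]12CC[C@@H](C=C1)C(C)C2=O | intermediate
6 | (1R,4S)-1,3,3-trimethylbicyclo[2.2.2]oct-5-en-2-one | C[C@@]12CC[C@@H](C=C1)C(C)(C)C2=O | intermediate
7 | 2-bromopropene | CC(Br)=C | starting material
8 | isopropenyllithium | [Li]C(C)=C | intermediate
9 | (1R,2S,4S)-1,3,3-trimethyl-2-(prop-1-en-2-yl)bicyclo[2.2.2]oct-5-en-2-ol | C[C@@]12CC[C@@H](C=C1)C(C)(C)[C@@]2(O)C(C)=C | intermediate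
10 | potassium alkoxide of 9 | C[C@@]12CC[C@@H](C=C1)C(C)(C)[C@@]2([O-])C(C)=C.[K+] | intermediate
11 | potassium (4aR,8aS)-1,1,3,6-tetramethyl-1,4,4a,7,8,8a-hexahydronaphthalen-2-olate | CC1=C[C@H]2CC(C)=C([O-])C(C)(C)[C@H]2CC1.[K+] | intermediate
12 | (4aR,8aS)-1,1,3,6-tetramethyl-1,4,4a,7,8,8a-hexahydronaphthalen-2-yl trifluoromethanesulfonate | CC1=C[C@H]2CC(C)=C(OS(=O)(=O)C(F)(F)F)C(C)(C)[C@H]2CC1 | intermediate
13 | geranyl acetate | CC(C)=CCC/C(C)=C/COC(C)=O | starting material
14 | 6,7-epoxygeranyl acetate (racemic at C6) | CC1(C)OC1CC/C(C)=C/COC(C)=O | intermediate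
15 | (E)-6,7-dihydroxy-3,7-dimethyloct-2-en-1-yl acetate (racemic) | CC(C)(O)C(O)CC/C(C)=C/COC(C)=O | intermediate
16 | (E)-6-acetoxy-4-methylhex-4-enal | O=CCC/C(C)=C/COC(C)=O | intermediate
17 | (R)-4-benzyl-3-propionyloxazolidin-2-one | CCC(=O)N1[C@H](Cc2ccccc2)COC1=O | starting material
18 | (Z)-dibutylboron enolate of 17 | C/C=C(\OB(CCCC)CCCC)N1[C@H](Cc2ccccc2)COC1=O | intermediate
19 | (R)-4-benzyl-3-[(2R,3S,6E)-8-acetoxy-3-hydroxy-2,6-dimethyloct-6-enoyl]oxazolidin-2-one | CC(=O)OC/C=C(C)/CC[C@H](O)[C@@H](C)C(=O)N1[C@H](Cc2ccccc2)COC1=O | intermediate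
20 | (2E,6S,7S)-6,8-dihydroxy-3,7-dimethyloct-2-en-1-yl acetate | CC(=O)OC/C=C(C)/CC[C@H](O)[C@@H](C)CO | intermediate
21 | (2E,6S,7S)-8-[(tert-butyldiphenylsilyl)oxy]-6-hydroxy-3,7-dimethyloct-2-en-1-yl acetate | CC(=O)OC/C=C(C)/CC[C@H](O)[C@@H](C)CO[Si](c1ccccc1)(c1ccccc1)C(C)(C)C | intermediate
22 | (2E,6S,7S)-8-[(tert-butyldiphenylsilyl)oxy]-3,7-dimethyl-6-(methylsulfonyloxy)oct-2-en-1-yl acetate | CC(=O)OC/C=C(C)/CC[C@H](OS(C)(=O)=O)[C@@H](C)CO[Si](c1ccccc1)(c1ccccc1)C(C)(C)C | intermediate
23 | (2S,3S,6E)-1-[(tert-butyldiphenylsilyl)oxy]-8-hydroxy-2,6-dimethyloct-6-en-3-yl methanesulfonate | OC/C=C(C)/CC[C@H](OS(C)(=O)=O)[C@@H](C)CO[Si](c1ccccc1)(c1ccccc1)C(C)(C)C | intermediate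
24 | (2S,3S)-1-[(tert-butyldiphenylsilyl)oxy]-5-[(2R,3R)-3-(hydroxymethyl)-2-methyloxiran-2-yl]-2-methylpentan-3-yl methanesulfonate | OC[C@H]1O[C@]1(C)CC[C@H](OS(C)(=O)=O)[C@@H](C)CO[Si](c2ccccc2)(c2ccccc2)C(C)(C)C | intermediate
25 | (2S,3S,6S,7R)-1-[(tert-butyldiphenylsilyl)oxy]-6-hydroperoxy-7,8-dihydroxy-2,6-dimethyloctan-3-yl methanesulfonate | OC[C@@H](O)[C@@](C)(OO)CC[C@H](OS(C)(=O)=O)[C@@H](C)CO[Si](c1ccccc1)(c1ccccc1)C(C)(C)C | intermediate
26 | (1R)-1-[(3S,6R)-6-{(2S)-1-[(tert-butyldiphenylsilyl)oxy]propan-2-yl}-3-methyl-1,2-dioxan-3-yl]ethane-1,2-diol | OC[C@@H](O)[C@]1(C)CC[C@H]([C@@H](C)CO[Si](c2ccccc2)(c2ccccc2)C(C)(C)C)OO1 | intermediate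
27 | (3S,6R)-6-{(2S)-1-[(tert-butyldiphenylsilyl)oxy]propan-2-yl}-3-methyl-1,2-dioxane-3-carbaldehyde | O=C[C@]1(C)CC[C@H]([C@@H](C)CO[Si](c2ccccc2)(c2ccccc2)C(C)(C)C)OO1 | intermediate
28 | tert-butyl{(2S)-2-[(3R,6S)-6-ethynyl-6-methyl-1,2-dioxan-3-yl]propoxy}diphenylsilane | C#C[C@]1(C)CC[C@H]([C@@H](C)CO[Si](c2ccccc2)(c2ccccc2)C(C)(C)C)OO1 | intermediate
29 | coupled enyne (silyl ether; ring C2 joined to the dioxane quaternary carbon through C≡C) | CC1=C[C@H]2CC(C)=C(C#C[C@]3(C)CC[C@H]([C@@H](C)CO[Si](c4ccccc4)(c4ccccc4)C(C)(C)C)OO3)C(C)(C)[C@H]2CC1 | intermediate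
30 | Z-diene (cis-CH=CH in place of the alkyne of 29) | CC1=C[C@H]2CC(C)=C(/C=C\[C@]3(C)CC[C@H]([C@@H](C)CO[Si](c4ccccc4)(c4ccccc4)C(C)(C)C)OO3)C(C)(C)[C@H]2CC1 | intermediate
31 | saturated silyl ether (CH2CH2 link) | CC1=C[C@H]2CC(C)=C(CC[C@]3(C)CC[C@H]([C@@H](C)CO[Si](c4ccccc4)(c4ccccc4)C(C)(C)C)OO3)C(C)(C)[C@H]2CC1 | intermediate
32 | (2S)-2-[(3R,6R)-6-methyl-6-{2-[(4aR,8aS)-1,1,3,6-tetramethyl-1,4,4a,7,8,8a-hexahydronaphthalen-2-yl]ethyl}-1,2-dioxan-3-yl]propan-1-ol | CC1=C[C@H]2CC(C)=C(CC[C@]3(C)CC[C@H]([C@@H](C)CO)OO3)C(C)(C)[C@H]2CC1 | intermediate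
33 | (2R)-2-[(3R,6R)-6-methyl-6-{2-[(4aR,8aS)-1,1,3,6-tetramethyl-1,4,4a,7,8,8a-hexahydronaphthalen-2-yl]ethyl}-1,2-dioxan-3-yl]propanal | CC1=C[C@H]2CC(C)=C(CC[C@]3(C)CC[C@H]([C@@H](C)C=O)OO3)C(C)(C)[C@H]2CC1 | intermediate
34 | CNP0122760.1, (2R)-2-[(3R,6R)-6-methyl-6-{2-[(4aR,8aS)-1,1,3,6-tetramethyl-1,4,4a,7,8,8a-hexahydronaphthalen-2-yl]ethyl}-1,2-dioxan-3-yl]propanoic acid | CC1=C[C@H]2CC(C)=C(CC[C@]3(C)CC[C@H]([C@@H](C)C(=O)O)OO3)C(C)(C)[C@H]2CC1 | target

Total step count: 22. Longest linear sequence: 17 steps (from 13 to 34, steps 6 to 22); the bicyclic branch reaches triflate 12 in 5 steps.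

Steps most likely to fail

Step 14 (perhydrolysis). Ionisation at the tertiary oxirane carbon may run ahead of peroxide attack and erode configuration at the future quaternary dioxane carbon. Attack at the secondary oxirane carbon may compete, or the β-hydroxy hydroperoxide may suffer acid-induced C–C cleavage. The fallback reverses the order in which the two C–O bonds of the peroxide are made, so that the tertiary carbon is attacked intramolecularly. It sets out from allylic alcohol 23. Treatment with 2-methoxyprop-2-yl hydroperoxide and CsOH in DMF displaces the mesylate with inversion and should give the secondary peroxyketal F1. Sharpless epoxidation with D-(−)-tartrate as in step 13 should give the epoxy peroxyketal F2. Brief acid treatment (camphorsulfonic acid, wet CH2Cl2) unmasks the secondary hydroperoxide F3. F3 opens the protonated epoxide 6-exo at the tertiary carbon with inversion and so comes back to the route at dioxane diol 26 with both ring carbons in the same configuration, leaving out steps 14 and 15.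

Step 17 (alkyne homologation). Methoxide or the diazophosphonate anion may add to the α-peroxy aldehyde, and the alkoxide so formed may fragment with heterolysis of the O–O bond before the carbene pathway is completed. The fallback gives up the alkyne and forms the side-chain bond by an sp3–sp2 coupling. It sets out from aldehyde 27, which is methylenated with salt-free methylenetriphenylphosphorane at low temperature (Wittig reaction) to the vinyl dioxane F4. 9-BBN adds anti-Markovnikov to give the primary B-alkyl borane F5. F5 is coupled without isolation with triflate 12 in a B-alkyl Suzuki–Miyaura reaction (PdCl2(dppf), AsPh3, Cs2CO3, DMF/THF/H2O). This comes back to the route at the saturated silyl ether 31, so steps 18 and 19 are no longer needed.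

Step 18 (Sonogashira coupling). Transmetalation and reductive elimination at the tetrasubstituted alkenylpalladium, flanked by the gem-dimethyl carbon, may be slow. Copper-mediated oxidative dimerisation of the alkyne or decay of the propargylic peroxide under amine and copper could then take over. The fallback exchanges the roles of the partners in a copper-free and amine-free coupling and sets out from 12 and 28. Triflate 12 is converted by Miyaura borylation (B2pin2, PdCl2(dppf), KOPh, toluene) into the alkenyl pinacol boronate F6. Alkyne 28 is iodinated (N-iodosuccinimide, cat. AgNO3, acetone) to the 1-iodoalkyne F7. Suzuki–Miyaura coupling of the two (Pd(PPh3)4, Cs2CO3, THF/H2O) comes back to the route at enyne 29.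

Further compounds
F1 | step 14 | (2S,3R,6E)-1-[(tert-butyldiphenylsilyl)oxy]-8-hydroxy-2,6-dimethyloct-6-en-3-yl 2-methoxyprop-2-yl peroxide | OC/C=C(C)/CC[C@@H](OOC(C)(C)OC)[C@@H](C)CO[Si](c1ccccc1)(c1ccccc1)C(C)(C)C
F2 | step 14 | (2R,3R)-epoxy alcohol of F1 | OC[C@H]1O[C@]1(C)CC[C@@H](OOC(C)(C)OC)[C@@H](C)CO[Si](c2ccccc2)(c2ccccc2)C(C)(C)C
F3 | step 14 | secondary hydroperoxide from F2 (epoxy alcohol intact) | OC[C@H]1O[C@]1(C)CC[C@@H](OO)[C@@H](C)CO[Si](c2ccccc2)(c2ccccc2)C(C)(C)C
F4 | step 17 | tert-butyl{(2S)-2-[(3R,6S)-6-ethenyl-6-methyl-1,2-dioxan-3-yl]propoxy}diphenylsilane | C=C[C@]1(C)CC[C@H]([C@@H](C)CO[Si](c2ccccc2)(c2ccccc2)C(C)(C)C)OO1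
F5 | step 17 | 9-{2-[dioxanyl]ethyl}-9-borabicyclo[3.3.1]nonane from F4 | B1(CC[C@]2(C)CC[C@H]([C@@H](C)CO[Si](c3ccccc3)(c3ccccc3)C(C)(C)C)OO2)C2CCCC1CCC2
F6 | step 18 | 2-[(4aR,8aS)-1,1,3,6-tetramethyl-1,4,4a,7,8,8a-hexahydronaphthalen-2-yl]-4,4,5,5-tetramethyl-1,3,2-dioxaborolane | CC1=C[C@H]2CC(C)=C(B3OC(C)(C)C(C)(C)O3)C(C)(C)[C@H]2CC1
F7 | step 18 | tert-butyl{(2S)-2-[(3R,6S)-6-(iodoethynyl)-6-methyl-1,2-dioxan-3-yl]propoxy}diphenylsilane | IC#C[C@]1(C)CC[C@H]([C@@H](C)CO[Si](c2ccccc2)(c2ccccc2)C(C)(C)C)OO1
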